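**Plan**

1. Retrosynthetic cuts, in order: the seven O–CH3 bonds together with the C2 configuration (trans from cis); the aryl–vinyl bond at C5 of the benzofuran (Heck); the C2–C3 bond of the dihydrofuran ring (the ring-forming cut); the C3–aryl bond via a diaryl ketone (Grignard) and the O1–C2 bond as a plain benzyl aryl ether (Williamson).
2. Forward: all four benzene rings are bought. The bromosalicylaldehyde takes the 3,4-dimethoxybenzyl group on oxygen and the 3,5-dimethoxyphenyl group on the carbonyl carbon. The dihydrofuran ring is the only ring made and is closed last by C2–C3 bond formation; the styryl arm is then joined and the methyl ethers are removed.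
3. Enabling feature: C2 is both benzylic (catechol ring) and α to O1, so its C–H bond is hydridic. C3 sits between two aryl rings, so it can be reached as a donor/donor rhodium carbene from a diaryl ketone. O1–C7a–C3a hold the two carbons 1,5 to each other; both would be electrophilic benzylic sites in polar logic, so the carbene is what allows their union.
4. Stereochemistry: C3 (S) is set by the chiral Rh(II) carboxylate in the insertion. C2 is formed cis (R) and then inverted to S (trans, the more stable isomer) by reversible C2–O1 ionisation, which the para oxygen of the catechol ring permits. The E alkene comes from the Heck reaction.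

Key step: step 5

Assumption: Rh2(S-PTAD)4 is taken to induce the 3S configuration; if the sense of induction is the opposite, the commercial mirror-image catalyst Rh2(R-PTAD)4 is used with no other change.
Assumption: in step 7 the epimerisation at C2 is taken to run ahead of ether cleavage, so the trans heptamethyl ether 12 is listed as the unisolated intermediate.

**Route**

Step 1
Reactants: 1 5-bromo-2-hydroxy-4-methoxybenzaldehyde; 2 3,4-dimethoxybenzyl bromide
Product: 3 5-bromo-2-[(3,4-dimethoxybenzyl)oxy]-4-methoxybenzaldehyde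
Conditions: K2CO3, DMF, 60 °C
Reagents that add atoms: none
Why: Williamson ether synthesis, in which the only phenoxide present displaces bromide from the reactive primary benzylic halide (SN2); no stereocentre is formed.

Step 2
Reactants: 3 5-bromo-2-[(3,4-dimethoxybenzyl)oxy]-4-methoxybenzaldehyde; 4 (3,5-dimethoxyphenyl)magnesium chloride (commercial THF solution)
Product: 5 rac-{5-bromo-2-[(3,4-dimethoxybenzyl)oxy]-4-methoxyphenyl}(3,5-dimethoxyphenyl)methanol
Conditions: THF, 0 °C; then sat. aq NH4Cl
Reagents that add atoms: none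
Why: Grignard 1,2-addition to the aldehyde at 0 °C, where an aryl Grignard does not exchange with the aryl bromide; the carbinol centre is racemic and is erased in step 3.

Step 3
Reactants: 5 rac-{5-bromo-2-[(3,4-dimethoxybenzyl)oxy]-4-methoxyphenyl}(3,5-dimethoxyphenyl)methanol
Product: 6 {5-bromo-2-[(3,4-dimethoxybenzyl)oxy]-4-methoxyphenyl}(3,5-dimethoxyphenyl)methanone
Conditions: Dess–Martin periodinane, CH2Cl2, rt
Reagents that add atoms: none
Why: Dess–Martin oxidation of a secondary benzhydryl alcohol to the diaryl ketone under near-neutral conditions that should leave the benzyl aryl ether and the aryl bromide untouched.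

Step 4
Reactants: 6 {5-bromo-2-[(3,4-dimethoxybenzyl)oxy]-4-methoxyphenyl}(3,5-dimethoxyphenyl)methanone
Product: 7 {5-bromo-2-[(3,4-dimethoxybenzyl)oxy]-4-methoxyphenyl}(3,5-dimethoxyphenyl)methanone hydrazone (E/Z mixture)
Conditions: N2H4·H2O (excess), AcOH (cat.), EtOH, 90 °C, sealed tube
Reagents that add atoms: hydrazine hydrate, NN.O
Why: hydrazone formation by condensation of hydrazine with the diaryl ketone, driven by excess hydrazine and heat against the ortho-alkoxy hindrance; the C=N geometry is irrelevant because both isomers give the same diazo compound.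

Step 5
Reactants: 7 {5-bromo-2-[(3,4-dimethoxybenzyl)oxy]-4-methoxyphenyl}(3,5-dimethoxyphenyl)methanone hydrazone
Product: 9 (2R,3S)-5-bromo-2-(3,4-dimethoxyphenyl)-3-(3,5-dimethoxyphenyl)-6-methoxy-2,3-dihydro-1-benzofuran (cis), via diazo compound 8 (not isolated)
Conditions: MnO2 (8 equiv), CH2Cl2, 0 °C; filter; slow addition to Rh2(S-PTAD)4 (1 mol %), CH2Cl2, −20 °C to rt
Reagents that add atoms: none
Why: MnO2 dehydrogenates the hydrazone to diaryldiazomethane 8, from which the chiral dirhodium tetracarboxylate expels N2 to give a donor/donor Rh carbene at C3; this carbene takes the hydridic hydrogen from the 1,5-related OCH2Ar carbon (C2) through a six-membered array, and the resulting Rh-bound C3/oxocarbenium C2 pair collapses at once to the C2–C3 bond. The closest known reaction type is the enantioselective intramolecular 1,5-C–H insertion of donor/donor carbenes generated from 2-(benzyloxy)benzophenone hydrazones, which gives cis-2,3-diaryl-2,3-dihydrobenzofurans. The dihydrofuran ring (O1, C2, C3, C3a, C7a) is closed by this 1,5-insertion, the C2–C3 bond forming in a formal 5-endo collapse onto the O1=C2 oxocarbenium. C3 is set by the catalyst, whose phthalimido/adamantyl carboxylate pocket exposes one face of the carbene to the C–H bond, and C2 is set relative to C3 (cis) because bond formation should follow hydride transfer faster than the C2 aryl group can rotate. The step needs chemoselectivity for this one C–H bond over azine formation, carbene dimerisation and attack on the methoxy groups: only the OCH2 group is 1,5 to the carbene, it is doubly activated by O1 and the electron-rich 3,4-dimethoxyphenyl ring, the donor/donor carbene is only weakly electrophilic, and slow addition keeps the diazo concentration low.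

Step 6
Reactants: 9 (2R,3S)-5-bromo-2-(3,4-dimethoxyphenyl)-3-(3,5-dimethoxyphenyl)-6-methoxy-2,3-dihydro-1-benzofuran; 10 3,5-dimethoxystyrene
Product: 11 (2R,3S)-2-(3,4-dimethoxyphenyl)-3-(3,5-dimethoxyphenyl)-5-[(E)-2-(3,5-dimethoxyphenyl)ethenyl]-6-methoxy-2,3-dihydro-1-benzofuran (cis heptamethyl ether)
Conditions: Pd(OAc)2 (5 mol %), P(o-tol)3 (10 mol %), NaOAc, DMA, 120 °C
Reagents that add atoms: none
Why: Mizoroki–Heck reaction, in which oxidative addition to the aryl bromide, syn carbopalladation at the unsubstituted styrene carbon and syn β-hydride elimination should give the E-stilbene, the non-acidic conditions leaving the C2 and C3 centres untouched.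

Step 7
Reactants: 11 (2R,3S)-2-(3,4-dimethoxyphenyl)-3-(3,5-dimethoxyphenyl)-5-[(E)-2-(3,5-dimethoxyphenyl)ethenyl]-6-methoxy-2,3-dihydro-1-benzofuran
Product: 13 (2S,3S)-2-(3,4-dihydroxyphenyl)-3-(3,5-dihydroxyphenyl)-5-[(E)-2-(3,5-dihydroxyphenyl)ethenyl]-2,3-dihydro-1-benzofuran-6-ol (target), via trans heptamethyl ether 12 (not isolated)
Conditions: BBr3 (14 equiv), CH2Cl2, −78 °C to rt; then H2O
Reagents that add atoms: none
Why: the Lewis acid should first ionise the C2–O1 bond reversibly to a para-methoxy-stabilised benzylic cation that recloses to the more stable 2,3-trans isomer with C3 untouched (acid-mediated C2 epimerisation of 2-aryl-2,3-dihydrobenzofurans), and then cleave all seven aryl methyl ethers by bromide attack on the boron-coordinated methyl groups (BBr3 demethylation), the aryl borates being hydrolysed on work-up.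

**Compound list**

1 | 5-bromo-2-hydroxy-4-methoxybenzaldehyde | O=Cc1cc(Br)c(OC)cc1O | starting material
2 | 3,4-dimethoxybenzyl bromide | COc1ccc(CBr)cc1OC | starting material
3 | 5-bromo-2-[(3,4-dimethoxybenzyl)oxy]-4-methoxybenzaldehyde | O=Cc1cc(Br)c(OC)cc1OCc1ccc(OC)c(OC)c1 | intermediate
4 | (3,5-dimethoxyphenyl)magnesium chloride | COc1cc(OC)cc([Mg]Cl)c1 | starting material
5 | rac-{5-bromo-2-[(3,4-dimethoxybenzyl)oxy]-4-methoxyphenyl}(3,5-dimethoxyphenyl)methanol | OC(c1cc(OC)cc(OC)c1)c1cc(Br)c(OC)cc1OCc1ccc(OC)c(OC)c1 | intermediate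
6 | {5-bromo-2-[(3,4-dimethoxybenzyl)oxy]-4-methoxyphenyl}(3,5-dimethoxyphenyl)methanone | O=C(c1cc(OC)cc(OC)c1)c1cc(Br)c(OC)cc1OCc1ccc(OC)c(OC)c1 | intermediate
7 | hydrazone of ketone 6 (E/Z mixture) | NN=C(c1cc(OC)cc(OC)c1)c1cc(Br)c(OC)cc1OCc1ccc(OC)c(OC)c1 | intermediate
8 | 1-bromo-5-[diazo(3,5-dimethoxyphenyl)methyl]-4-[(3,4-dimethoxybenzyl)oxy]-2-methoxybenzene | [N-]=[N+]=C(c1cc(OC)cc(OC)c1)c1cc(Br)c(OC)cc1OCc1ccc(OC)c(OC)c1 | intermediate (not isolated)
9 | (2R,3S)-5-bromo-2-(3,4-dimethoxyphenyl)-3-(3,5-dimethoxyphenyl)-6-methoxy-2,3-dihydro-1-benzofuran (cis) | Brc1cc2c(cc1OC)O[C@@H](c1ccc(OC)c(OC)c1)[C@H]2c1cc(OC)cc(OC)c1 | intermediate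
10 | 3,5-dimethoxystyrene | C=Cc1cc(OC)cc(OC)c1 | starting material
11 | (2R,3S)-2-(3,4-dimethoxyphenyl)-3-(3,5-dimethoxyphenyl)-5-[(E)-2-(3,5-dimethoxyphenyl)ethenyl]-6-methoxy-2,3-dihydro-1-benzofuran (cis heptamethyl ether) | COc1cc(OC)cc(/C=C/c2cc3c(cc2OC)O[C@@H](c2ccc(OC)c(OC)c2)[C@H]3c2cc(OC)cc(OC)c2)c1 | intermediate
12 | (2S,3S)-2-(3,4-dimethoxyphenyl)-3-(3,5-dimethoxyphenyl)-5-[(E)-2-(3,5-dimethoxyphenyl)ethenyl]-6-methoxy-2,3-dihydro-1-benzofuran (trans heptamethyl ether) | COc1cc(OC)cc(/C=C/c2cc3c(cc2OC)O[C@H](c2ccc(OC)c(OC)c2)[C@H]3c2cc(OC)cc(OC)c2)c1 | intermediate (not isolated)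
13 | (2S,3S)-2-(3,4-dihydroxyphenyl)-3-(3,5-dihydroxyphenyl)-5-[(E)-2-(3,5-dihydroxyphenyl)ethenyl]-2,3-dihydro-1-benzofuran-6-ol | Oc1cc(O)cc(/C=C/c2cc3c(cc2O)O[C@H](c2ccc(O)c(O)c2)[C@H]3c2cc(O)cc(O)c2)c1 | target

**Count and risks**

Total step count: 7. Longest linear sequence: 7 steps (1 to 13).

Steps most likely to fail:

Step 5 (key step). The insertion may lose facial control or cis selectivity with this heavily methoxylated diaryl carbene, or the diazo compound may be diverted to the azine or carbene dimer. The fallback avoids the carbene; it sets out from ketone 6 and comes back at 12. Phosphazene base P4-t-Bu in toluene at 80 °C should deprotonate the OCH2Ar group; the carbanion adds to the ketone and dehydration gives 5-bromo-2-(3,4-dimethoxyphenyl)-3-(3,5-dimethoxyphenyl)-6-methoxy-1-benzofuran F1. Ionic hydrogenation (Et3SiH, TFA, CH2Cl2) should reduce the furan C2=C3 bond and, under the acid, settle on racemic trans-5-bromo-2-(3,4-dimethoxyphenyl)-3-(3,5-dimethoxyphenyl)-6-methoxy-2,3-dihydro-1-benzofuran F2. Preparative chromatography on a chiral stationary phase then delivers (2S,3S)-5-bromo-2-(3,4-dimethoxyphenyl)-3-(3,5-dimethoxyphenyl)-6-methoxy-2,3-dihydro-1-benzofuran F3. Heck coupling of F3 with 10 under the conditions of step 6 gives the trans heptamethyl ether 12, which is isolated here and enters step 7.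

Step 7. The ring-opened C2 cation or the protonated electron-rich stilbene may alkylate other rings (oligomerisation), proton loss at C3 of the ring-opened cation may erode enantiopurity, and ether cleavage may stay incomplete. The fallback keeps the stilbene away from BBr3 and ends with a mild methanolysis; it sets out from bromide 9 and comes back at 13. BBr3 in CH2Cl2 (−78 °C to rt) on 9 should give, with the same C2 epimerisation, (2S,3S)-5-bromo-2-(3,4-dihydroxyphenyl)-3-(3,5-dihydroxyphenyl)-2,3-dihydro-1-benzofuran-6-ol F4. Ac2O/pyridine converts it into (2S,3S)-5-bromo-2-(3,4-diacetoxyphenyl)-3-(3,5-diacetoxyphenyl)-2,3-dihydro-1-benzofuran-6-yl acetate F5, which can be purified on silica. Heck coupling of F5 with purchased 3,5-diacetoxystyrene (Pd(OAc)2, P(o-tol)3, NaOAc, DMA, 110 °C) should give the heptaacetate of the target F6. Methanolysis with catalytic K2CO3 in degassed MeOH at 0 °C then releases 13.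

Step 6. Oxidative addition to the electron-rich, ortho-alkoxy aryl bromide may be slow, leading to catalyst decomposition, protodebromination or some 1,1-diaryl (branched) insertion. The fallback replaces the alkene C–H coupling by a cross-coupling with a preformed E-alkenyl partner; it sets out from 9 and comes back at 11. Suzuki–Miyaura coupling of 9 with purchased (E)-2-(3,5-dimethoxyphenyl)ethenylboronic acid pinacol ester (Pd(dppf)Cl2, K3PO4, dioxane/H2O, 80 °C) should give 11 directly with the olefin geometry and position fixed by the reagent; no new compound is made on the way (F0).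

**Further compounds**

F1 | step 5 | 5-bromo-2-(3,4-dimethoxyphenyl)-3-(3,5-dimethoxyphenyl)-6-methoxy-1-benzofuran | COc1cc(OC)cc(-c2c(-c3ccc(OC)c(OC)c3)oc3cc(OC)c(Br)cc23)c1
F2 | step 5 | racemic trans-5-bromo-2-(3,4-dimethoxyphenyl)-3-(3,5-dimethoxyphenyl)-6-methoxy-2,3-dihydro-1-benzofuran | Brc1cc2c(cc1OC)O[C@H](c1ccc(OC)c(OC)c1)[C@H]2c1cc(OC)cc(OC)c1.Brc1cc2c(cc1OC)O[C@@H](c1ccc(OC)c(OC)c1)[C@@H]2c1cc(OC)cc(OC)c1
F3 | step 5 | (2S,3S)-5-bromo-2-(3,4-dimethoxyphenyl)-3-(3,5-dimethoxyphenyl)-6-methoxy-2,3-dihydro-1-benzofuran | Brc1cc2c(cc1OC)O[C@H](c1ccc(OC)c(OC)c1)[C@H]2c1cc(OC)cc(OC)c1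
F4 | step 7 | (2S,3S)-5-bromo-2-(3,4-dihydroxyphenyl)-3-(3,5-dihydroxyphenyl)-2,3-dihydro-1-benzofuran-6-ol | Brc1cc2c(cc1O)O[C@H](c1ccc(O)c(O)c1)[C@H]2c1cc(O)cc(O)c1
F5 | step 7 | (2S,3S)-5-bromo-2-(3,4-diacetoxyphenyl)-3-(3,5-diacetoxyphenyl)-2,3-dihydro-1-benzofuran-6-yl acetate | Brc1cc2c(cc1OC(C)=O)O[C@H](c1ccc(OC(C)=O)c(OC(C)=O)c1)[C@H]2c1cc(OC(C)=O)cc(OC(C)=O)c1
F6 | step 7 | heptaacetate of the target | CC(=O)Oc1cc(OC(C)=O)cc(/C=C/c2cc3c(cc2OC(C)=O)O[C@H](c2ccc(OC(C)=O)c(OC(C)=O)c2)[C@H]3c2cc(OC(C)=O)cc(OC(C)=O)c2)c1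
F0 | step 6 | none | none
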